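Start from the early times: at 20.0 min the west flask, a kinetic resolution over a single-handed catalyst, shows just 1.8 % left-handed product, so take the pace from the north-west run.

| flask | left-handed substrate | right-handed substrate | solid reagent | precatalyst | remark | time |
|---|---|---|---|---|---|---|
| west | 0.19 M | 0.19 M | 0.57 M | 9.7 mM | the very flask that is asked about, followed so far |  |
| north-west | 0.19 M | 0.19 M | 0.57 M | 15 mM | run made earlier |  |
| flask | 0.19 M | 0.19 M | 0.570 M | 9.7 mM |  | 4.0 h |

| run | time / min | right-handed substrate / % | left-handed substrate / % | left-handed product / % |
|---|---|---|---|---|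
| west | 2.50 | 51.2 | 49.2 | 0 |
| west | 6.00 | 50.9 | 50.1 | 2.4 |
| west | 12.0 | 49.6 | 48.1 | 1.1 |
| west | 20.0 | 50.8 | 50.2 | 1.8 |
| north-west | 8.00 | 49.6 | 49.0 | 0.3 |
| north-west | 20.0 | 51.1 | 48.0 | 3.1 |
| north-west | 40.0 | 51.1 | 41.3 | 6.6 |
| north-west | 90.0 | 48.4 | 19.0 | 26.8 |

(standard deviation of a reading: 1 percentage point)

- free catalyst is single-handed; left-handed substrate and right-handed substrate are mirror images of each other, charged as a racemate, each of them at the stated concentration
- solid reagent is a solid; its amount is given per volume of the solution
- steps that have been proposed: free catalyst + left-handed substrate <-> catalyst intermediate A; free catalyst + right-handed substrate <-> catalyst intermediate B; partner + catalyst intermediate A -> free catalyst + left-handed product; partner + catalyst intermediate B -> free catalyst + right-handed product; partner <-> dormant form; solid reagent <-> partner; precatalyst <-> free catalyst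
- at the start none of the solid reagent is in solution

* whether the excess of right-handed substrate over left-handed substrate among what is left of the two reaches 80 % by 4.0 h (no / yes)
* the highest excess of right-handed substrate over left-handed substrate among what is left of the two up to 4.0 h

Define the allowed ratio q, the left-handed over the right-handed substrate left at the wanted excess, as one minus the excess over one plus the excess: 0.111. In the west flask, with right-handed substrate at 50.8 %, left-handed substrate must fall from 50.2 % to 5.64 %. Take the late north-west product gain, scaled by precatalyst to the west flask: 0.00261 min⁻¹ of the charge. My own reckoning for the west flask then arrives at 3.18 h, earlier than the 4.0 h allowed.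

The forecast says yes, with a top of 92 %: “The solid supplies ample partner.”

The west flask gives yes, with a top of >99.9 %, and the wanted excess arrives at 2.52 h.

    free catalyst + left-handed substrate ⇌ catalyst intermediate A (K = 73.7 M⁻¹, k = 3.82 M⁻¹ s⁻¹)
    free catalyst + right-handed substrate ⇌ catalyst intermediate B (K = 2.95 M⁻¹, k = 2.86 M⁻¹ s⁻¹)
    partner + catalyst intermediate A → free catalyst + left-handed product (k = 0.0981 M⁻¹ s⁻¹)
    partner + catalyst intermediate B → free catalyst + right-handed product (k = 0.0320 M⁻¹ s⁻¹)
    partner ⇌ dormant form (K = 29.0, k = 1.69 × 10⁻⁴ s⁻¹)
    solid reagent ⇌ partner, rate k6*(cs6 - [partner]) while solid is left; crystals form when [partner] > cs6 (solubility = 0.170 M, k = 2.26 × 10⁻⁴ s⁻¹)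
    precatalyst ⇌ free catalyst (K = 1.50, k = 2.97 × 10⁻⁴ s⁻¹)

Apply q to the west flask: with 48.1 % right-handed substrate left at that moment, left-handed substrate stands near 5.34 %. One proven contributor to the excess of right-handed substrate, not the main reason, is the reverse step of catalyst intermediate B, which hands right-handed substrate back. Remove that step in the simulated run and the excess at 4.0 h goes from >99.9 % to −79.9 %, which turns the answer on reaching the wanted excess. In that run without the step, at 4.0 h, q holds the other way round: right-handed substrate left is near 0.111 of the left-handed substrate left.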